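## Analysis of the target

Arecatannin A2 (27) is a linear procyanidin tetramer. Four flavan-3-ol units, each a chroman (ring A fused to the pyran ring C) with a catechol ring B on C2, are joined by three bonds from C4 of one unit to C8 of the next. The three upper units are epicatechin units (2R,3R, ring B and 3-hydroxyl cis), and each carries its interflavan bond on the face of ring C opposite the 3-hydroxyl (4β, 3,4-trans). The terminal unit is (+)-catechin (2R,3S) with a C4 methylene, so there are eleven stereocentres, nine of them in three identical C2–C3–C4 triads. There are sixteen phenolic and four secondary hydroxyls. The phloroglucinol and catechol rings oxidise easily, a free 4'-hydroxyl allows base-induced opening of ring C with loss of the C2 configuration, and each interflavan bond is a doubly activated diarylmethine that acid cleaves back to a C4 cation. The difficulty is the repeated C4–C8 bond: each one needs control of position (C8 against C6), of C4 configuration and of chain length among aromatic rings of nearly equal nucleophilicity, on ever larger fragments. The plan rests on the top unit: its ring C is made of O1 and C4a, which belong to a phloroglucinol-type ring A, and of the chain C2–C3–C4, in which C2 carries ring B and C4 carries C8 of the second unit. With C2 at the ketone level this is a 3,5-dioxygenated phenol joined through its ortho carbon and its oxygen to the β-carbon and the carbonyl carbon of a chalcone.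

## Retrosynthetic reasoning

27 ⇐ 26. No skeletal bond is cut. All sixteen phenols and the three lower secondary hydroxyls are carried as benzyl ethers, so the last step is one neutral hydrogenolysis. The free polyphenol, with its acid-, base- and air-sensitivity, appears only at the very end.

26 ⇐ 25. The O1–C2 bond of the top unit is cut to the phenol and a benzylic carbinol. This bond is chosen because it can be closed by displacement with inversion. C2 can then be set in an open chain by carbonyl reduction, free of the conformational bias of ring C, which would favour hydride delivery to the wrong face of a cyclic C2 oxocarbenium ion. The forward step must invert C2 cleanly and leave the neighbouring C3 hydroxyl alone.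

25 ⇐ 24 ⇐ 21 (through 22 and 23). The C2 carbinol is traced to the aryl ketone 24, and the C3 oxygen to oxidation of the C2=C3 enol ether of 21. Both new centres then derive from C4. The oxidant approaches anti to the C4 substituent, which gives the 3,4-trans relation. The C3 hydroxyl in turn directs the hydride through a chelate, which gives the anti diol needed for a 2,3-cis ring after inversion.

21 ⇐ 17 + 18. This is the central disconnection: C4–C4a and O1–C2 are cut together, which removes ring C, ring A and the C4 stereocentre in one move. It is placed here because ring B and the C2 carbon are then delivered ready-made by the enone, and the point of attachment to the trimer is already fixed in 17. The forward reaction has to join the ortho carbon of 18 to the β-carbon of 17 on one face and condense the phenol oxygen with the ketone. A chiral phosphoric acid is proposed to control the face.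

17 ⇐ 14 + 16, and 14 ⇐ 12 (through 13). The enone double bond is cut by an aldol condensation logic to the aldehyde 14 and the aryl methyl ketone 16. The formyl carbon, the future C4, is traced to the bromine of 12 by halogen–lithium exchange and formylation. The regiochemistry of the top interflavan bond is thus decided by where the bromine sits, not by relative nucleophilicity.

12 ⇐ 8 + 11, 11 ⇐ 9 (through 10), and 9 ⇐ 8 + 3. The two lower interflavan bonds are cut at C4–C8 to a flavan-4-yl cation equivalent 8 and the nucleophiles 11 and 3. This is the established way of making such bonds. It is used here on purpose, so that the only unprecedented event in the route is the annulation. The bromine at C8 of 8 blocks self-condensation, is removed once (9 to 11) to expose the next nucleophilic site, and is kept the second time as the handle for 14. The same coupling is not chosen for the third bond. There the trimer would be the nucleophile, with four free ring A positions and two acid-labile interflavan bonds exposed to a Lewis acid and a cation. In the annulation the trimer is the limiting electrophile and the monomeric phenol 18 can be used in excess. The cation coupling is kept in reserve for that bond.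

8 ⇐ 7 ⇐ 6 ⇐ 5 ⇐ 4, 3 ⇐ 2 ⇐ 1, and 16 ⇐ 15. These are functional-group steps: benzylation in two stages (phenols under mild base first, then the secondary hydroxyl), bromination at C8 and oxidation at C4. The six stereocentres at C2 and C3 of the three lower units come unchanged from 1 and 4.

## Alternatives that were turned down

Alternative 1: Ring C is opened at O1–C8a. The six-membered lactone A1, 5,7-dibenzyloxy-4-(penta-O-benzylcatechin-8-yl)chroman-2-one, is traced to the five-membered ketone A2, 4,6-dibenzyloxy-3-(penta-O-benzylcatechin-8-yl)indan-1-one. The forward key step is a Baeyer–Villiger oxidation in which a peracid inserts oxygen between the carbonyl carbon and the ring A carbon.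
- For: the C4–C4a bond and the C4 stereocentre exist before ring C forms, and the migrating aryl carbon keeps its place, so there is no ortho/para question on ring A. The indanone stereocentre could come from asymmetric conjugate arylation. On regiochemical certainty of the ring closure this route is stronger than the chosen one.
- Against: A1 has neither ring B nor the C3 oxygen. An aryl nucleophile must still be added once to the lactone carbonyl, where over-addition competes, and the product is the same kind of hydroxyaryl ketone that the chosen route reaches directly. The migrating carbon has both benzyloxy groups meta, which do not help migration, and the peracid meets several phloroglucinol-type rings with free positions open to hydroxylation. A2 must itself be built on C8 of the lower fragment by a separate sequence.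
- Comparison: the chosen strategy gives up the certainty of an oxygen insertion, but forms the bond to ring A, the C4 centre and ring C in one operation, with ring B in place, from a chalcone two steps from the bromide.

Alternative 2: The cut is C4–C4a, with O1–C2 already present as an aryl ether. In A4, an open-chain C4 methyl ether whose C2 oxygen carries a 3,5-dibenzyloxyphenyl group, a boron Lewis acid ionises C4. The ortho carbon of the tethered aryl ether then closes ring C to give A3, perbenzylated epicatechin-(4β→8)-catechin (identical with 11).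
- For: C2 and C3 are fixed beforehand in an acyclic chain by dependable dihydroxylation-type chemistry. The C4 configuration follows from the ring conformation during closure (C4 aryl pseudo-axial, trans to the 3-benzyloxy group). The closure is intramolecular, so ortho attack is guaranteed, and nothing unprecedented is asked of a catalyst. In stereochemical predictability this alternative is stronger.
- Against: A4 needs an aryl ether at an electron-rich benzylic carbon of defined configuration, made by displacement with a hindered phenol where ionisation competes. The whole C2–C3–C4 chain must be grown linearly on C8 of the lower fragment. At the trimer stage a strong Lewis acid would also meet two acid-labile interflavan bonds and several free nucleophilic ring positions.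
- Comparison: the chosen strategy replaces the long linear preparation by a three-step entry (formylation, condensation, annulation), uses only a weak Brønsted acid, and still leaves C2 and C3 to be set relative to C4.

Alternative 3: The cut is the C2=C3 double bond of a flav-2-ene. Diene A6 carries an α-aryl vinyl ether on the ring A oxygen and a vinyl group on C4. A second-generation ruthenium benzylidene metathesis catalyst closes it to A5, 5,7-dibenzyloxy-2-(3,4-dibenzyloxyphenyl)-4-(penta-O-benzylcatechin-8-yl)-4H-chromene, the dimer-level analogue of 21.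
- For: A5 enters the same end game as 21. The conditions are neutral, so neither retro-Friedel–Crafts cleavage nor hydride loss from C4 is to be feared, and closure cannot go to the wrong position of ring A. In mildness and regiochemical certainty it is at least as strong as the chosen step.
- Against: metathesis creates no stereocentre. The C4 methine, bearing two similar electron-rich aryl groups and a vinyl group, would have to be made enantioselectively earlier, and no dependable method exists for that. The partners are a 1,1-disubstituted electron-rich enol ether and a hindered allylic olefin, a slow case in which ruthenium hydride isomerisation of the vinyl group into conjugation would erase C4. The vinyl ether also needs esterification and carbonyl methylenation on a hindered phenol.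
- Comparison: the chosen annulation forms the same ring together with C4–C4a, O1–C2 and the stereocentre in one step from two simple partners.

Key step: step 13

Assumptions (remarks on the chemistry):
- The lower trimer is assembled by the established acid-mediated C4→C8 coupling of benzylated flavan-3-ols, so (−)-epicatechin (4) is an additional starting material and the annulation is used once.
- The enantiomer of the phosphoric acid is chosen so that it delivers the phenol to the required face of the enone. The sense of induction cannot be derived with certainty, and both enantiomers are equally available.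
- "Trimer-8-yl" means C8 of the top unit of penta-O-benzylepicatechin-(4β→8)-penta-O-benzylepicatechin-(4β→8)-penta-O-benzylcatechin. Flavan numbering (O1, C2, C3, C4, C4a, C8a) is also used for open-chain intermediates of the top unit.

## Route

Step 1
Reactants: 1 (+)-catechin
Product: 2 5,7,3',4'-tetra-O-benzyl-(+)-catechin
Conditions: BnBr, K2CO3, DMF, 0 °C to rt, Ar
Reagents that add atoms: benzyl bromide BrCc1ccccc1
Why: Williamson etherification; carbonate deprotonates only the four phenols, so the 3-hydroxyl stays free, and the mild base with early capping of the 4'-hydroxyl avoids opening of ring C and C2 epimerisation.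

Step 2
Reactants: 2 5,7,3',4'-tetra-O-benzyl-(+)-catechin
Product: 3 3,5,7,3',4'-penta-O-benzyl-(+)-catechin
Conditions: NaH, BnBr, DMF, 0 °C to rt
Reagents that add atoms: benzyl bromide BrCc1ccccc1
Why: Williamson etherification of the secondary alkoxide; with every phenol capped the quinone methide route to epimerisation is closed, so C2 and C3 are untouched.

Step 3
Reactants: 4 (−)-epicatechin
Product: 5 5,7,3',4'-tetra-O-benzyl-(−)-epicatechin
Conditions: BnBr, K2CO3, DMF, 0 °C to rt, Ar
Reagents that add atoms: benzyl bromide BrCc1ccccc1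
Why: Williamson etherification of the four phenols under the same mild conditions as step 1; the 2,3-cis stereocentres are not affected.

Step 4
Reactants: 5 5,7,3',4'-tetra-O-benzyl-(−)-epicatechin
Product: 6 3,5,7,3',4'-penta-O-benzyl-(−)-epicatechin
Conditions: NaH, BnBr, DMF, 0 °C to rt
Reagents that add atoms: benzyl bromide BrCc1ccccc1
Why: Williamson etherification of the axial secondary hydroxyl; the benzyl ether survives the later organolithium and hydroxide steps and leaves with the others at the end.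

Step 5
Reactants: 6 3,5,7,3',4'-penta-O-benzyl-(−)-epicatechin
Product: 7 8-bromo-3,5,7,3',4'-penta-O-benzylepicatechin
Conditions: N-bromosuccinimide, CH2Cl2, −20 °C to 0 °C, dark
Reagents that add atoms: N-bromosuccinimide O=C1CCC(=O)N1Br
Why: Electrophilic aromatic bromination; of the two activated positions of ring A, C8 (between a benzyloxy group and the ring oxygen) is less hindered than C6 (between two benzyloxy groups). The bromine first caps C8 against self-condensation and later serves as the handle for formylation.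

Step 6
Reactants: 7 8-bromo-3,5,7,3',4'-penta-O-benzylepicatechin
Product: 8 8-bromo-4β-(2-ethoxyethoxy)-3,5,7,3',4'-penta-O-benzylepicatechin
Conditions: 2,3-dichloro-5,6-dicyano-1,4-benzoquinone (DDQ), 2-ethoxyethanol, CH2Cl2, rt
Reagents that add atoms: 2-ethoxyethanol CCOCCO
Why: Benzylic oxidation by hydride abstraction from C4, which is ortho/para to three ether oxygens of ring A; the alcohol captures the cation anti to the axial 3-benzyloxy group. Simple benzyl ethers are not oxidised under these conditions, and the C4 configuration is immaterial because it is lost on ionisation.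

Step 7
Reactants: 8 8-bromo-4β-(2-ethoxyethoxy)-3,5,7,3',4'-penta-O-benzylepicatechin; 3 3,5,7,3',4'-penta-O-benzyl-(+)-catechin
Product: 9 8-bromo-penta-O-benzylepicatechin-(4β→8)-penta-O-benzylcatechin
Conditions: Me3SiOSO2CF3 (0.2 equiv), 3 (1.5 equiv), CH2Cl2, −78 °C; Et3N quench
Reagents that add atoms: none
Why: Lewis acid-mediated Friedel–Crafts coupling of a flavan-4-yl cation; C8 of 3 attacks the cation from the face opposite the 3-benzyloxy group and ring B, which sets the 4β (3,4-trans) stereocentre. The bromine on 8 suppresses self-condensation, so near-equimolar amounts suffice.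

Step 8
Reactants: 9 8-bromo-penta-O-benzylepicatechin-(4β→8)-penta-O-benzylcatechin
Product: 11 penta-O-benzylepicatechin-(4β→8)-penta-O-benzylcatechin, via 8-lithio dimer 10 (not isolated)
Conditions: n-BuLi, THF, −78 °C; then MeOH, −78 °C to rt
Reagents that add atoms: none
Why: Bromine–lithium exchange is faster than benzylic deprotonation at −78 °C, and protonation of the 2,6-dioxygenated aryllithium 10 unmasks C8 of the top unit as the next nucleophilic site.

Step 9
Reactants: 8 8-bromo-4β-(2-ethoxyethoxy)-3,5,7,3',4'-penta-O-benzylepicatechin; 11 penta-O-benzylepicatechin-(4β→8)-penta-O-benzylcatechin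
Product: 12 8-bromo-penta-O-benzylepicatechin-(4β→8)-penta-O-benzylepicatechin-(4β→8)-penta-O-benzylcatechin
Conditions: Me3SiOSO2CF3 (0.2 equiv), 11 (1.2 equiv), CH2Cl2, −78 °C; Et3N quench
Reagents that add atoms: none
Why: The same cation coupling; C8 of the top unit of 11 is the only free position flanked by the ring oxygen and not by two benzyloxy groups, so the cation from 8 should attack there, again trans to its 3-benzyloxy group. The product keeps the bromine at C8 of the new top unit.

Step 10
Reactants: 12 8-bromo-penta-O-benzylepicatechin-(4β→8)-penta-O-benzylepicatechin-(4β→8)-penta-O-benzylcatechin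
Product: 14 8-formyl-penta-O-benzylepicatechin-(4β→8)-penta-O-benzylepicatechin-(4β→8)-penta-O-benzylcatechin, via 8-lithio trimer 13 (not isolated)
Conditions: n-BuLi, THF, −78 °C; DMF, −78 °C to 0 °C; H2O
Reagents that add atoms: N,N-dimethylformamide CN(C)C=O
Why: Bromine–lithium exchange and Bouveault-type formylation of the aryllithium; the carbon that becomes C4 of the top unit is placed exactly on C8.

Step 11
Reactants: 15 3',4'-dihydroxyacetophenone
Product: 16 3',4'-dibenzyloxyacetophenone
Conditions: BnBr, K2CO3, DMF, rt to 60 °C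
Reagents that add atoms: benzyl bromide BrCc1ccccc1
Why: Williamson etherification of both catechol hydroxyls, giving the ring B ketone in the protecting-group pattern of the rest of the molecule.

Step 12
Reactants: 14 8-formyl-penta-O-benzylepicatechin-(4β→8)-penta-O-benzylepicatechin-(4β→8)-penta-O-benzylcatechin; 16 3',4'-dibenzyloxyacetophenone
Product: 17 (E)-1-(3,4-dibenzyloxyphenyl)-3-(trimer-8-yl)prop-2-en-1-one
Conditions: KOH, EtOH/THF, rt to 40 °C
Reagents that add atoms: none
Why: Claisen–Schmidt condensation; the enolate of 16 adds to the non-enolisable aldehyde and E1cB dehydration gives the conjugated (E)-enone. No stereocentre of the fully etherified trimer is base-labile.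

Step 13
Reactants: 17 (E)-1-(3,4-dibenzyloxyphenyl)-3-(trimer-8-yl)prop-2-en-1-one; 18 3,5-dibenzyloxyphenol
Product: 21 5,7-dibenzyloxy-2-(3,4-dibenzyloxyphenyl)-4β-(trimer-8-yl)-4H-chromene, via Friedel–Crafts ketone 19 (not isolated), via chroman-2-ol hemiketal 20 (not isolated)
Conditions: 3,3'-bis(2,4,6-triisopropylphenyl)-1,1'-binaphthyl-2,2'-diyl hydrogen phosphate (10 mol%, in the enantiomer that leads to the 4β series), 18 (3 equiv), 5 Å molecular sieves, toluene, 0 °C to rt, Ar, dark
Reagents that add atoms: none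
Why: Proposed new method: the phosphoric acid hydrogen-bonds the carbonyl oxygen of 17 and the hydroxyl of 18, and the phenol carbon ortho to the hydroxyl and para to a benzyloxy group adds to the β-carbon (C4–C4a), whose developing positive charge is carried by the trioxygenated ring A of the trimer; tautomerisation gives ketone 19. The phenol oxygen then adds to the ketone carbonyl (6-exo-trig) to give hemiketal 20, which loses water through the C2 oxocarbenium ion to the enol ether 21 (O1–C2), the sieves drawing the sequence forward. The closest known reaction type is the acid-catalysed Friedel–Crafts conjugate addition and cyclodehydration of electron-rich phenols and naphthols with enones to 4-aryl-4H-chromenes, whose chiral phosphoric acid versions are established only for two-point-binding enones such as β,γ-unsaturated α-keto esters; the extension here is to a simple chalcone. The one new stereocentre, C4, is set in the C–C bond-forming step by the catalyst, whose 3,3'-aryl groups leave one face of the hydrogen-bonded s-cis enone open; the nearest stereocentre of 17 is four bonds from the β-carbon, so substrate bias should be small. Ortho instead of para C-alkylation is secured by delivery through the hydrogen-bonded hydroxyl and by the greater hindrance of the position between the two benzyloxy groups; a para adduct cannot cyclise and is separated, and O-alkylation is reversible. The acid is too weak to ionise the interflavan bonds of the trimer, and exclusion of air and of stronger acid guards against hydride loss from C4 of 21 to a flavylium ion. C2 and C3 remain trigonal, so both can be set afterwards from C4.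

Step 14
Reactants: 21 5,7-dibenzyloxy-2-(3,4-dibenzyloxyphenyl)-4β-(trimer-8-yl)-4H-chromene
Product: 24 (2R)-1-(3,4-dibenzyloxyphenyl)-2-hydroxy-3-(2-hydroxy-4,6-dibenzyloxyphenyl)-3-(trimer-8-yl)propan-1-one, via 2α,3α-epoxide 22 (not isolated), via chromane-2,3-diol hemiketal 23 (not isolated)
Conditions: dimethyldioxirane (1.1 equiv, acetone), CH2Cl2, −40 °C; then THF/H2O, pH 7 phosphate buffer, 0 °C
Reagents that add atoms: dimethyldioxirane CC1(C)OO1; water O
Why: Dioxirane epoxidation of the electron-rich enol ether occurs anti to the pseudo-axial C4 substituent, which fixes the C3–O bond trans to the interflavan bond. The 2-aryl epoxy ether 22 opens at C2, hydration gives hemiketal 23, and ring–chain tautomerism releases the aryl ketone and the phenol (Rubottom-type α-hydroxylation of an enol ether).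

Step 15
Reactants: 24 (2R)-1-(3,4-dibenzyloxyphenyl)-2-hydroxy-3-(2-hydroxy-4,6-dibenzyloxyphenyl)-3-(trimer-8-yl)propan-1-one
Product: 25 (1S,2R)-1-(3,4-dibenzyloxyphenyl)-3-(2-hydroxy-4,6-dibenzyloxyphenyl)-3-(trimer-8-yl)propane-1,2-diol
Conditions: Zn(BH4)2 (excess), Et2O/CH2Cl2, −20 °C to 0 °C; H2O
Reagents that add atoms: none
Why: Cram-chelate reduction; zinc bridges the carbonyl and α-hydroxyl oxygens in a five-membered chelate, and hydride adds from the face bearing the C3 hydrogen, away from the diarylmethyl group. This gives the anti (erythro) diol with the S configuration at flavan C2.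

Step 16
Reactants: 25 (1S,2R)-1-(3,4-dibenzyloxyphenyl)-3-(2-hydroxy-4,6-dibenzyloxyphenyl)-3-(trimer-8-yl)propane-1,2-diol
Product: 26 5,7,3',4'-tetra-O-benzylepicatechin-(4β→8)-penta-O-benzylepicatechin-(4β→8)-penta-O-benzylepicatechin-(4β→8)-penta-O-benzylcatechin
Conditions: PPh3, diisopropyl azodicarboxylate, THF, 0 °C to rt
Reagents that add atoms: none
Why: Intramolecular Mitsunobu etherification; the phenol displaces the activated benzylic C2 oxygen with inversion (6-exo-tet), which turns the 2S carbinol into the 2R ether with ring B cis to the 3-hydroxyl. The benzylic position is displaced in preference to C3, where attack would need a five-membered closure at a non-activated carbon.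

Step 17
Reactants: 26 5,7,3',4'-tetra-O-benzylepicatechin-(4β→8)-penta-O-benzylepicatechin-(4β→8)-penta-O-benzylepicatechin-(4β→8)-penta-O-benzylcatechin
Product: 27 arecatannin A2
Conditions: H2 (1 atm), Pd(OH)2/C, THF/MeOH/H2O, rt; filtration under Ar, lyophilisation
Reagents that add atoms: none
Why: Hydrogenolysis of the nineteen benzyl ethers under neutral conditions leaves the acid-labile interflavan bonds and all eleven stereocentres untouched.

## Compound list

1 | (+)-catechin, (2R,3S) | Oc1cc(O)c2c(c1)O[C@H](c1ccc(O)c(O)c1)[C@@H](O)C2 | starting material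
2 | 5,7,3',4'-tetra-O-benzyl-(+)-catechin | c3ccccc3COc1cc(OCc3ccccc3)c2c(c1)O[C@H](c1ccc(OCc3ccccc3)c(OCc3ccccc3)c1)[C@@H](O)C2 | intermediate
3 | 3,5,7,3',4'-penta-O-benzyl-(+)-catechin | c3ccccc3COc1cc(OCc3ccccc3)c2c(c1)O[C@H](c1ccc(OCc3ccccc3)c(OCc3ccccc3)c1)[C@@H](OCc3ccccc3)C2 | intermediate
4 | (−)-epicatechin, (2R,3R) | Oc1cc(O)c2c(c1)O[C@H](c1ccc(O)c(O)c1)[C@H](O)C2 | starting material
5 | 5,7,3',4'-tetra-O-benzyl-(−)-epicatechin | c3ccccc3COc1cc(OCc3ccccc3)c2c(c1)O[C@H](c1ccc(OCc3ccccc3)c(OCc3ccccc3)c1)[C@H](O)C2 | intermediate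
6 | 3,5,7,3',4'-penta-O-benzyl-(−)-epicatechin | c3ccccc3COc1cc(OCc3ccccc3)c2c(c1)O[C@H](c1ccc(OCc3ccccc3)c(OCc3ccccc3)c1)[C@H](OCc3ccccc3)C2 | intermediate
7 | 8-bromo-3,5,7,3',4'-penta-O-benzylepicatechin | Brc1c(OCc3ccccc3)cc(OCc3ccccc3)c2c1O[C@H](c1ccc(OCc3ccccc3)c(OCc3ccccc3)c1)[C@H](OCc3ccccc3)C2 | intermediate
8 | 8-bromo-4β-(2-ethoxyethoxy)-3,5,7,3',4'-penta-O-benzylepicatechin (alkoxy group trans to the 3-benzyloxy group) | Brc1c(OCc3ccccc3)cc(OCc3ccccc3)c2c1O[C@H](c1ccc(OCc3ccccc3)c(OCc3ccccc3)c1)[C@H](OCc3ccccc3)[C@H]2OCCOCC | intermediate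
9 | 8-bromo-penta-O-benzylepicatechin-(4β→8)-penta-O-benzylcatechin | Brc1c(OCc3ccccc3)cc(OCc3ccccc3)c2c1O[C@H](c1ccc(OCc3ccccc3)c(OCc3ccccc3)c1)[C@H](OCc3ccccc3)[C@H]2c1c(OCc3ccccc3)cc(OCc3ccccc3)c2c1O[C@H](c1ccc(OCc3ccccc3)c(OCc3ccccc3)c1)[C@@H](OCc3ccccc3)C2 | intermediate
10 | 8-lithio-penta-O-benzylepicatechin-(4β→8)-penta-O-benzylcatechin | [Li]c1c(OCc3ccccc3)cc(OCc3ccccc3)c2c1O[C@H](c1ccc(OCc3ccccc3)c(OCc3ccccc3)c1)[C@H](OCc3ccccc3)[C@H]2c1c(OCc3ccccc3)cc(OCc3ccccc3)c2c1O[C@H](c1ccc(OCc3ccccc3)c(OCc3ccccc3)c1)[C@@H](OCc3ccccc3)C2 | intermediate (not isolated)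
11 | penta-O-benzylepicatechin-(4β→8)-penta-O-benzylcatechin | c3ccccc3COc1cc(OCc3ccccc3)c2c(c1)O[C@H](c1ccc(OCc3ccccc3)c(OCc3ccccc3)c1)[C@H](OCc3ccccc3)[C@H]2c1c(OCc3ccccc3)cc(OCc3ccccc3)c2c1O[C@H](c1ccc(OCc3ccccc3)c(OCc3ccccc3)c1)[C@@H](OCc3ccccc3)C2 | intermediate
12 | 8-bromo-penta-O-benzylepicatechin-(4β→8)-penta-O-benzylepicatechin-(4β→8)-penta-O-benzylcatechin (bromine at C8 of the top unit) | Brc1c(OCc3ccccc3)cc(OCc3ccccc3)c2c1O[C@H](c1ccc(OCc3ccccc3)c(OCc3ccccc3)c1)[C@H](OCc3ccccc3)[C@H]2c1c(OCc3ccccc3)cc(OCc3ccccc3)c2c1O[C@H](c1ccc(OCc3ccccc3)c(OCc3ccccc3)c1)[C@H](OCc3ccccc3)[C@H]2c1c(OCc3ccccc3)cc(OCc3ccccc3)c2c1O[C@H](c1ccc(OCc3ccccc3)c(OCc3ccccc3)c1)[C@@H](OCc3ccccc3)C2 | intermediate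
13 | 8-lithio analogue of 12 | [Li]c1c(OCc3ccccc3)cc(OCc3ccccc3)c2c1O[C@H](c1ccc(OCc3ccccc3)c(OCc3ccccc3)c1)[C@H](OCc3ccccc3)[C@H]2c1c(OCc3ccccc3)cc(OCc3ccccc3)c2c1O[C@H](c1ccc(OCc3ccccc3)c(OCc3ccccc3)c1)[C@H](OCc3ccccc3)[C@H]2c1c(OCc3ccccc3)cc(OCc3ccccc3)c2c1O[C@H](c1ccc(OCc3ccccc3)c(OCc3ccccc3)c1)[C@@H](OCc3ccccc3)C2 | intermediate (not isolated)
14 | 8-formyl-penta-O-benzylepicatechin-(4β→8)-penta-O-benzylepicatechin-(4β→8)-penta-O-benzylcatechin | O=Cc1c(OCc3ccccc3)cc(OCc3ccccc3)c2c1O[C@H](c1ccc(OCc3ccccc3)c(OCc3ccccc3)c1)[C@H](OCc3ccccc3)[C@H]2c1c(OCc3ccccc3)cc(OCc3ccccc3)c2c1O[C@H](c1ccc(OCc3ccccc3)c(OCc3ccccc3)c1)[C@H](OCc3ccccc3)[C@H]2c1c(OCc3ccccc3)cc(OCc3ccccc3)c2c1O[C@H](c1ccc(OCc3ccccc3)c(OCc3ccccc3)c1)[C@@H](OCc3ccccc3)C2 | intermediate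
15 | 3',4'-dihydroxyacetophenone | CC(=O)c1ccc(O)c(O)c1 | starting material
16 | 3',4'-dibenzyloxyacetophenone | CC(=O)c1ccc(OCc2ccccc2)c(OCc2ccccc2)c1 | intermediate
17 | (E)-1-(3,4-dibenzyloxyphenyl)-3-(trimer-8-yl)prop-2-en-1-one | O=C(c1ccc(OCc3ccccc3)c(OCc3ccccc3)c1)/C=C/c1c(OCc3ccccc3)cc(OCc3ccccc3)c2c1O[C@H](c1ccc(OCc3ccccc3)c(OCc3ccccc3)c1)[C@H](OCc3ccccc3)[C@H]2c1c(OCc3ccccc3)cc(OCc3ccccc3)c2c1O[C@H](c1ccc(OCc3ccccc3)c(OCc3ccccc3)c1)[C@H](OCc3ccccc3)[C@H]2c1c(OCc3ccccc3)cc(OCc3ccccc3)c2c1O[C@H](c1ccc(OCc3ccccc3)c(OCc3ccccc3)c1)[C@@H](OCc3ccccc3)C2 | intermediate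
18 | 3,5-dibenzyloxyphenol | Oc1cc(OCc2ccccc2)cc(OCc2ccccc2)c1 | starting material
19 | 1-(3,4-dibenzyloxyphenyl)-3-(2-hydroxy-4,6-dibenzyloxyphenyl)-3-(trimer-8-yl)propan-1-one (C3 configured as C4 of 21) | O=C(c1ccc(OCc3ccccc3)c(OCc3ccccc3)c1)C[C@H](c1c(O)cc(OCc3ccccc3)cc1OCc3ccccc3)c1c(OCc3ccccc3)cc(OCc3ccccc3)c2c1O[C@H](c1ccc(OCc3ccccc3)c(OCc3ccccc3)c1)[C@H](OCc3ccccc3)[C@H]2c1c(OCc3ccccc3)cc(OCc3ccccc3)c2c1O[C@H](c1ccc(OCc3ccccc3)c(OCc3ccccc3)c1)[C@H](OCc3ccccc3)[C@H]2c1c(OCc3ccccc3)cc(OCc3ccccc3)c2c1O[C@H](c1ccc(OCc3ccccc3)c(OCc3ccccc3)c1)[C@@H](OCc3ccccc3)C2 | intermediate (not isolated)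
20 | 5,7-dibenzyloxy-2-(3,4-dibenzyloxyphenyl)-4β-(trimer-8-yl)chroman-2-ol (both C2 epimers) | c3ccccc3COc1cc(OCc3ccccc3)c2c(c1)OC(O)(c1ccc(OCc3ccccc3)c(OCc3ccccc3)c1)C[C@H]2c1c(OCc3ccccc3)cc(OCc3ccccc3)c2c1O[C@H](c1ccc(OCc3ccccc3)c(OCc3ccccc3)c1)[C@H](OCc3ccccc3)[C@H]2c1c(OCc3ccccc3)cc(OCc3ccccc3)c2c1O[C@H](c1ccc(OCc3ccccc3)c(OCc3ccccc3)c1)[C@H](OCc3ccccc3)[C@H]2c1c(OCc3ccccc3)cc(OCc3ccccc3)c2c1O[C@H](c1ccc(OCc3ccccc3)c(OCc3ccccc3)c1)[C@@H](OCc3ccccc3)C2 | intermediate (not isolated)
21 | 5,7-dibenzyloxy-2-(3,4-dibenzyloxyphenyl)-4β-(trimer-8-yl)-4H-chromene (C4 configured as in 27) | c3ccccc3COc1cc(OCc3ccccc3)c2c(c1)OC(c1ccc(OCc3ccccc3)c(OCc3ccccc3)c1)=C[C@H]2c1c(OCc3ccccc3)cc(OCc3ccccc3)c2c1O[C@H](c1ccc(OCc3ccccc3)c(OCc3ccccc3)c1)[C@H](OCc3ccccc3)[C@H]2c1c(OCc3ccccc3)cc(OCc3ccccc3)c2c1O[C@H](c1ccc(OCc3ccccc3)c(OCc3ccccc3)c1)[C@H](OCc3ccccc3)[C@H]2c1c(OCc3ccccc3)cc(OCc3ccccc3)c2c1O[C@H](c1ccc(OCc3ccccc3)c(OCc3ccccc3)c1)[C@@H](OCc3ccccc3)C2 | intermediate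
22 | 2α,3α-epoxide of 21 (oxirane anti to the 4β substituent) | c3ccccc3COc1cc(OCc3ccccc3)c2c(c1)O[C@]4(c1ccc(OCc3ccccc3)c(OCc3ccccc3)c1)O[C@@H]4[C@H]2c1c(OCc3ccccc3)cc(OCc3ccccc3)c2c1O[C@H](c1ccc(OCc3ccccc3)c(OCc3ccccc3)c1)[C@H](OCc3ccccc3)[C@H]2c1c(OCc3ccccc3)cc(OCc3ccccc3)c2c1O[C@H](c1ccc(OCc3ccccc3)c(OCc3ccccc3)c1)[C@H](OCc3ccccc3)[C@H]2c1c(OCc3ccccc3)cc(OCc3ccccc3)c2c1O[C@H](c1ccc(OCc3ccccc3)c(OCc3ccccc3)c1)[C@@H](OCc3ccccc3)C2 | intermediate (not isolated)
23 | 5,7-dibenzyloxy-2-(3,4-dibenzyloxyphenyl)-4β-(trimer-8-yl)chromane-2,3α-diol (both C2 epimers; 3-hydroxyl trans to the C4 substituent) | c3ccccc3COc1cc(OCc3ccccc3)c2c(c1)OC(O)(c1ccc(OCc3ccccc3)c(OCc3ccccc3)c1)[C@H](O)[C@H]2c1c(OCc3ccccc3)cc(OCc3ccccc3)c2c1O[C@H](c1ccc(OCc3ccccc3)c(OCc3ccccc3)c1)[C@H](OCc3ccccc3)[C@H]2c1c(OCc3ccccc3)cc(OCc3ccccc3)c2c1O[C@H](c1ccc(OCc3ccccc3)c(OCc3ccccc3)c1)[C@H](OCc3ccccc3)[C@H]2c1c(OCc3ccccc3)cc(OCc3ccccc3)c2c1O[C@H](c1ccc(OCc3ccccc3)c(OCc3ccccc3)c1)[C@@H](OCc3ccccc3)C2 | intermediate (not isolated)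
24 | (2R)-1-(3,4-dibenzyloxyphenyl)-2-hydroxy-3-(2-hydroxy-4,6-dibenzyloxyphenyl)-3-(trimer-8-yl)propan-1-one (C3 configured as C4 of 21) | O=C(c1ccc(OCc3ccccc3)c(OCc3ccccc3)c1)[C@H](O)[C@H](c1c(O)cc(OCc3ccccc3)cc1OCc3ccccc3)c1c(OCc3ccccc3)cc(OCc3ccccc3)c2c1O[C@H](c1ccc(OCc3ccccc3)c(OCc3ccccc3)c1)[C@H](OCc3ccccc3)[C@H]2c1c(OCc3ccccc3)cc(OCc3ccccc3)c2c1O[C@H](c1ccc(OCc3ccccc3)c(OCc3ccccc3)c1)[C@H](OCc3ccccc3)[C@H]2c1c(OCc3ccccc3)cc(OCc3ccccc3)c2c1O[C@H](c1ccc(OCc3ccccc3)c(OCc3ccccc3)c1)[C@@H](OCc3ccccc3)C2 | intermediate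
25 | (1S,2R)-1-(3,4-dibenzyloxyphenyl)-3-(2-hydroxy-4,6-dibenzyloxyphenyl)-3-(trimer-8-yl)propane-1,2-diol (anti diol; C3 configured as C4 of 21) | O[C@@H](c1ccc(OCc3ccccc3)c(OCc3ccccc3)c1)[C@H](O)[C@H](c1c(O)cc(OCc3ccccc3)cc1OCc3ccccc3)c1c(OCc3ccccc3)cc(OCc3ccccc3)c2c1O[C@H](c1ccc(OCc3ccccc3)c(OCc3ccccc3)c1)[C@H](OCc3ccccc3)[C@H]2c1c(OCc3ccccc3)cc(OCc3ccccc3)c2c1O[C@H](c1ccc(OCc3ccccc3)c(OCc3ccccc3)c1)[C@H](OCc3ccccc3)[C@H]2c1c(OCc3ccccc3)cc(OCc3ccccc3)c2c1O[C@H](c1ccc(OCc3ccccc3)c(OCc3ccccc3)c1)[C@@H](OCc3ccccc3)C2 | intermediate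
26 | 5,7,3',4'-tetra-O-benzylepicatechin-(4β→8)-penta-O-benzylepicatechin-(4β→8)-penta-O-benzylepicatechin-(4β→8)-penta-O-benzylcatechin (3-hydroxyl of the top unit free) | c3ccccc3COc1cc(OCc3ccccc3)c2c(c1)O[C@H](c1ccc(OCc3ccccc3)c(OCc3ccccc3)c1)[C@H](O)[C@H]2c1c(OCc3ccccc3)cc(OCc3ccccc3)c2c1O[C@H](c1ccc(OCc3ccccc3)c(OCc3ccccc3)c1)[C@H](OCc3ccccc3)[C@H]2c1c(OCc3ccccc3)cc(OCc3ccccc3)c2c1O[C@H](c1ccc(OCc3ccccc3)c(OCc3ccccc3)c1)[C@H](OCc3ccccc3)[C@H]2c1c(OCc3ccccc3)cc(OCc3ccccc3)c2c1O[C@H](c1ccc(OCc3ccccc3)c(OCc3ccccc3)c1)[C@@H](OCc3ccccc3)C2 | intermediate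
27 | arecatannin A2, epicatechin-(4β→8)-epicatechin-(4β→8)-epicatechin-(4β→8)-catechin | Oc1cc(O)c2c(c1)O[C@H](c1ccc(O)c(O)c1)[C@H](O)[C@H]2c1c(O)cc(O)c2c1O[C@H](c1ccc(O)c(O)c1)[C@H](O)[C@H]2c1c(O)cc(O)c2c1O[C@H](c1ccc(O)c(O)c1)[C@H](O)[C@H]2c1c(O)cc(O)c2c1O[C@H](c1ccc(O)c(O)c1)[C@@H](O)C2 | target

## Step count and least certain steps

Total step count: 17. Longest linear sequence: 14 steps (steps 3 to 10 and 12 to 17, from 4).

Step 13 (key step, proposed new method). The most likely failure is poor facial selectivity, because a simple chalcone offers the catalyst only one binding point. Other risks are sluggish activation of the donor-substituted enone by a weak acid, reversal of the C–C bond formation before ring closure (which would scramble C4), alkylation para to the phenol hydroxyl, and hydride loss from C4 of the product under acid. The fallback uses known chemistry and sets out from 12 and 8: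
- 12 is lithiated to 13 and protonated with methanol, as in step 8, to give the C8–H pentadeca-O-benzyl trimer F1.
- F1 in slight excess is coupled with the cation precursor 8 (Me3SiOSO2CF3, CH2Cl2, −78 °C), as in steps 7 and 9, to give the 8-bromo-perbenzylated tetramer F2.
- Hydrogenolysis of F2 over Pd(OH)2/C with triethylamine removes the twenty benzyl groups and the bromine and comes back to the route at 27.
The price is the lower regiochemical certainty of a trimer nucleophile with four free ring A positions.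

Step 16. The electron-rich benzylic oxyphosphonium ion may ionise, so that inversion at C2 is eroded, or the neighbouring C3 hydroxyl may take part (epoxide formation, or closure to a five-membered ring). The fallback changes the mode of activation and sets out from 25. Triethyl orthoformate and pyridinium p-toluenesulfonate in 1,2-dichloroethane at 60 °C form the cyclic orthoformate across the diol. Its dioxolanylium ion is opened by the phenol at the benzylic carbon with inversion, the known course of this flavan-3-ol cyclisation, to give the 3-O-formate of the tetramer F3. Methanolysis (K2CO3, MeOH) then returns to the route at 26.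

Step 15. Chelation control may be eroded if the zinc phenoxide formed from the free phenol competes as a ligand, and the α-hydroxy ketone may epimerise at C3 through enolisation before it is reduced. The fallback sets out from 24. The phenol alone is silylated (tert-butyldimethylsilyl chloride, imidazole, DMF, 0 °C) to the silyl ether F4. Zn(BH4)2 then reduces the ketone under the same chelate control, without a competing phenoxide, to the silylated anti diol F5. Bu4NF in THF removes the silyl group and comes back at 25.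

Step 14. The dioxirane may over-oxidise other electron-rich positions, the epoxy ether may rearrange by hydride shift to the 3-ketone before hydration, or attack may leak to the face syn to the C4 substituent. The fallback sets out from 21 and replaces epoxidation and hydrolysis by a direct dihydroxylation: OsO4 (catalytic) with N-methylmorpholine N-oxide in acetone/water adds both oxygens anti to the C4 substituent. This gives the hemiketal 23 without an epoxide intermediate; 23 opens to 24, where the route is rejoined.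

## Further compounds

F1 | step 13 | penta-O-benzylepicatechin-(4β→8)-penta-O-benzylepicatechin-(4β→8)-penta-O-benzylcatechin (C8–H trimer) | c3ccccc3COc1cc(OCc3ccccc3)c2c(c1)O[C@H](c1ccc(OCc3ccccc3)c(OCc3ccccc3)c1)[C@H](OCc3ccccc3)[C@H]2c1c(OCc3ccccc3)cc(OCc3ccccc3)c2c1O[C@H](c1ccc(OCc3ccccc3)c(OCc3ccccc3)c1)[C@H](OCc3ccccc3)[C@H]2c1c(OCc3ccccc3)cc(OCc3ccccc3)c2c1O[C@H](c1ccc(OCc3ccccc3)c(OCc3ccccc3)c1)[C@@H](OCc3ccccc3)C2
F2 | step 13 | 8-bromo-penta-O-benzylepicatechin-(4β→8)-penta-O-benzylepicatechin-(4β→8)-penta-O-benzylepicatechin-(4β→8)-penta-O-benzylcatechin | Brc1c(OCc3ccccc3)cc(OCc3ccccc3)c2c1O[C@H](c1ccc(OCc3ccccc3)c(OCc3ccccc3)c1)[C@H](OCc3ccccc3)[C@H]2c1c(OCc3ccccc3)cc(OCc3ccccc3)c2c1O[C@H](c1ccc(OCc3ccccc3)c(OCc3ccccc3)c1)[C@H](OCc3ccccc3)[C@H]2c1c(OCc3ccccc3)cc(OCc3ccccc3)c2c1O[C@H](c1ccc(OCc3ccccc3)c(OCc3ccccc3)c1)[C@H](OCc3ccccc3)[C@H]2c1c(OCc3ccccc3)cc(OCc3ccccc3)c2c1O[C@H](c1ccc(OCc3ccccc3)c(OCc3ccccc3)c1)[C@@H](OCc3ccccc3)C2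
F3 | step 16 | 3-O-formate of 26 (formate on the 3-oxygen of the top unit) | c3ccccc3COc1cc(OCc3ccccc3)c2c(c1)O[C@H](c1ccc(OCc3ccccc3)c(OCc3ccccc3)c1)[C@H](OC=O)[C@H]2c1c(OCc3ccccc3)cc(OCc3ccccc3)c2c1O[C@H](c1ccc(OCc3ccccc3)c(OCc3ccccc3)c1)[C@H](OCc3ccccc3)[C@H]2c1c(OCc3ccccc3)cc(OCc3ccccc3)c2c1O[C@H](c1ccc(OCc3ccccc3)c(OCc3ccccc3)c1)[C@H](OCc3ccccc3)[C@H]2c1c(OCc3ccccc3)cc(OCc3ccccc3)c2c1O[C@H](c1ccc(OCc3ccccc3)c(OCc3ccccc3)c1)[C@@H](OCc3ccccc3)C2
F4 | step 15 | O-tert-butyldimethylsilyl ether of 24 at the phenol | O=C(c1ccc(OCc3ccccc3)c(OCc3ccccc3)c1)[C@H](O)[C@H](c1c(O[Si](C)(C)C(C)(C)C)cc(OCc3ccccc3)cc1OCc3ccccc3)c1c(OCc3ccccc3)cc(OCc3ccccc3)c2c1O[C@H](c1ccc(OCc3ccccc3)c(OCc3ccccc3)c1)[C@H](OCc3ccccc3)[C@H]2c1c(OCc3ccccc3)cc(OCc3ccccc3)c2c1O[C@H](c1ccc(OCc3ccccc3)c(OCc3ccccc3)c1)[C@H](OCc3ccccc3)[C@H]2c1c(OCc3ccccc3)cc(OCc3ccccc3)c2c1O[C@H](c1ccc(OCc3ccccc3)c(OCc3ccccc3)c1)[C@@H](OCc3ccccc3)C2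
F5 | step 15 | O-tert-butyldimethylsilyl ether of 25 at the phenol | O[C@@H](c1ccc(OCc3ccccc3)c(OCc3ccccc3)c1)[C@H](O)[C@H](c1c(O[Si](C)(C)C(C)(C)C)cc(OCc3ccccc3)cc1OCc3ccccc3)c1c(OCc3ccccc3)cc(OCc3ccccc3)c2c1O[C@H](c1ccc(OCc3ccccc3)c(OCc3ccccc3)c1)[C@H](OCc3ccccc3)[C@H]2c1c(OCc3ccccc3)cc(OCc3ccccc3)c2c1O[C@H](c1ccc(OCc3ccccc3)c(OCc3ccccc3)c1)[C@H](OCc3ccccc3)[C@H]2c1c(OCc3ccccc3)cc(OCc3ccccc3)c2c1O[C@H](c1ccc(OCc3ccccc3)c(OCc3ccccc3)c1)[C@@H](OCc3ccccc3)C2
F0 | step 14 | none | none
A1 | alternative 1 | 5,7-dibenzyloxy-4-(penta-O-benzylcatechin-8-yl)chroman-2-one | c3ccccc3COc1cc(OCc3ccccc3)c2c(c1)OC(=O)C[C@H]2c1c(OCc3ccccc3)cc(OCc3ccccc3)c2c1O[C@H](c1ccc(OCc3ccccc3)c(OCc3ccccc3)c1)[C@@H](OCc3ccccc3)C2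
A2 | alternative 1 | 4,6-dibenzyloxy-3-(penta-O-benzylcatechin-8-yl)indan-1-one | c3ccccc3COc1cc(OCc3ccccc3)c2c(c1)C(=O)C[C@H]2c1c(OCc3ccccc3)cc(OCc3ccccc3)c2c1O[C@H](c1ccc(OCc3ccccc3)c(OCc3ccccc3)c1)[C@@H](OCc3ccccc3)C2
A3 | alternative 2 | perbenzylated epicatechin-(4β→8)-catechin | c3ccccc3COc1cc(OCc3ccccc3)c2c(c1)O[C@H](c1ccc(OCc3ccccc3)c(OCc3ccccc3)c1)[C@H](OCc3ccccc3)[C@H]2c1c(OCc3ccccc3)cc(OCc3ccccc3)c2c1O[C@H](c1ccc(OCc3ccccc3)c(OCc3ccccc3)c1)[C@@H](OCc3ccccc3)C2
A4 | alternative 2 | open-chain precursor: C4 methyl ether (either C4 epimer) bearing the penta-O-benzylcatechin-8-yl group, 3-benzyloxy group, and 3,5-dibenzyloxyphenyl ether and 3,4-dibenzyloxyphenyl group at C2 | COC(c1c(OCc3ccccc3)cc(OCc3ccccc3)c2c1O[C@H](c1ccc(OCc3ccccc3)c(OCc3ccccc3)c1)[C@@H](OCc3ccccc3)C2)[C@@H](OCc3ccccc3)[C@H](Oc1cc(OCc3ccccc3)cc(OCc3ccccc3)c1)c1ccc(OCc3ccccc3)c(OCc3ccccc3)c1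
A5 | alternative 3 | 5,7-dibenzyloxy-2-(3,4-dibenzyloxyphenyl)-4-(penta-O-benzylcatechin-8-yl)-4H-chromene | c3ccccc3COc1cc(OCc3ccccc3)c2c(c1)OC(c1ccc(OCc3ccccc3)c(OCc3ccccc3)c1)=C[C@H]2c1c(OCc3ccccc3)cc(OCc3ccccc3)c2c1O[C@H](c1ccc(OCc3ccccc3)c(OCc3ccccc3)c1)[C@@H](OCc3ccccc3)C2
A6 | alternative 3 | diene: 1-[2-(1-(3,4-dibenzyloxyphenyl)vinyloxy)-4,6-dibenzyloxyphenyl]-1-(penta-O-benzylcatechin-8-yl)prop-2-ene | C=C[C@H](c1c(OC(=C)c4ccc(OCc3ccccc3)c(OCc3ccccc3)c4)cc(OCc3ccccc3)cc1OCc3ccccc3)c1c(OCc3ccccc3)cc(OCc3ccccc3)c2c1O[C@H](c1ccc(OCc3ccccc3)c(OCc3ccccc3)c1)[C@@H](OCc3ccccc3)C2
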